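**Retrosynthetic overview**

1. Target 14 comes from the protected (2S)-flavanone 13 by one acid methanolysis that removes two MOM ethers and one aryl acetate.
2. Ring C is the only ring formed. A [3+3] annulation joins phenol 7 (ring A with O1 and C4a) and O-acetylsinapoyl chloride 10 (C4, C3, C2 and ring B): C4–C4a by magnesium-templated ortho-acylation, then O1–C2 by a catalyst-controlled 6-endo oxa-Michael addition that sets C2, the only stereocentre.
3. Enabling feature: ring A is a phloroglucinol. C4a lies ortho to the O1-bearing C8a and ortho/para to the C5 and C7 oxygens, so the magnesium phenoxide of O1 is acylated at C4a without a strong Lewis acid, and O1 is then held next to C2, the β-carbon of the aryl enone. O1 (para to the geranyl-bearing C6) is the only unmasked oxygen, which fixes the 6-geranyl pattern.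
4. Phenol 7 comes from phloroglucinol 1: bis-MOM ether, TIPS ether on the third oxygen, lithiation between the two MOM ethers and geranylation with 4, then desilylation. Acid chloride 10 comes from sinapic acid 8 by acetylation and chlorination.
5. Rings A and B are bought as arenes; order of ring formation: ring C only (step 7).

Key step: step 7

Remark on the chemistry: the sense of induction of the thiourea catalyst in step 7 is not fixed by precedent for this substrate class. The quinidine-derived catalyst is written; its quinine-derived pseudoenantiomer is to be used instead if that one delivers 2S.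

**Route**

Step 1
Reactants: 1 phloroglucinol (benzene-1,3,5-triol)
Product: 2 3,5-bis(methoxymethoxy)phenol
Conditions: MOMCl (2.0 equiv), i-Pr2NEt (2.2 equiv), DMF/CH2Cl2, 0 °C → rt
Reagents that add atoms: chloromethyl methyl ether (MOMCl), COCCl
Why: Williamson-type O-alkylation of three equivalent hydroxyls, so two equivalents of MOMCl should give the bis-ether statistically, to be separated from mono- and tris-ether, which can be recycled.

Step 2
Reactants: 2 3,5-bis(methoxymethoxy)phenol
Product: 3 [3,5-bis(methoxymethoxy)phenoxy]tri(propan-2-yl)silane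
Conditions: TIPSCl (1.1 equiv), imidazole (2.0 equiv), DMF, rt
Reagents that add atoms: triisopropylsilyl chloride (TIPSCl), CC(C)[Si](Cl)(C(C)C)C(C)C
Why: Imidazole-promoted silylation of the remaining phenol gives a bulky, non-directing silyl ether that marks the future O1 apart from the two MOM-protected oxygens.

Step 3
Reactants: 3 [3,5-bis(methoxymethoxy)phenoxy]tri(propan-2-yl)silane; 4 geranyl bromide [(2E)-1-bromo-3,7-dimethylocta-2,6-diene]
Product: 6 {4-[(2E)-3,7-dimethylocta-2,6-dien-1-yl]-3,5-bis(methoxymethoxy)phenoxy}tri(propan-2-yl)silane, via aryllithium 5 (not isolated)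
Conditions: n-BuLi (1.2 equiv), THF, 0 °C; CuBr·SMe2 (10 mol %), −78 °C; 4, −78 °C → rt
Reagents that add atoms: none
Why: Directed ortho-metalation should lithiate the carbon between the two coordinating MOM ethers rather than those next to the bulky silyl ether, and copper-catalysed SN2 allylation with geranyl bromide should keep the 2E double bond and place the chain para to the future O1.

Step 4
Reactants: 6 {4-[(2E)-3,7-dimethylocta-2,6-dien-1-yl]-3,5-bis(methoxymethoxy)phenoxy}tri(propan-2-yl)silane
Product: 7 4-[(2E)-3,7-dimethylocta-2,6-dien-1-yl]-3,5-bis(methoxymethoxy)phenol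
Conditions: TBAF (1.1 equiv), AcOH (1.1 equiv), THF, 0 °C
Reagents that add atoms: none
Why: Buffered fluoride cleavage of the aryl silyl ether should free O1 while the MOM ethers and the diene stay untouched.

Step 5
Reactants: 8 sinapic acid [(2E)-3-(4-hydroxy-3,5-dimethoxyphenyl)prop-2-enoic acid]
Product: 9 (2E)-3-[4-(acetyloxy)-3,5-dimethoxyphenyl]prop-2-enoic acid
Conditions: Ac2O (1.2 equiv), pyridine, 0 °C → rt; dilute aqueous HCl work-up
Reagents that add atoms: acetic anhydride, CC(=O)OC(C)=O
Why: O-Acetylation of the phenol masks ring B for steps 6 and 7 and makes the aryl group electron-poor, which later raises the electrophilicity of C2.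

Step 6
Reactants: 9 (2E)-3-[4-(acetyloxy)-3,5-dimethoxyphenyl]prop-2-enoic acid
Product: 10 4-[(1E)-3-chloro-3-oxoprop-1-en-1-yl]-2,6-dimethoxyphenyl acetate (O-acetylsinapoyl chloride)
Conditions: (COCl)2 (1.3 equiv), DMF (cat.), CH2Cl2, 0 °C → rt; volatiles removed, 10 used crude
Reagents that add atoms: oxalyl chloride, O=C(Cl)C(Cl)=O
Why: Acid chloride formation through the Vilsmeier-type chloroiminium species should leave the E-alkene and the aryl acetate unchanged.

Step 7
Reactants: 7 4-[(2E)-3,7-dimethylocta-2,6-dien-1-yl]-3,5-bis(methoxymethoxy)phenol; 10 O-acetylsinapoyl chloride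
Product: 13 4-[(2S)-6-[(2E)-3,7-dimethylocta-2,6-dien-1-yl]-5,7-bis(methoxymethoxy)-4-oxo-3,4-dihydro-2H-chromen-2-yl]-2,6-dimethoxyphenyl acetate, via bromomagnesium phenoxide 11 (not isolated), via 2′-hydroxychalcone 12 (not isolated)
Conditions: one pot: 7 (1.05 equiv), EtMgBr (1.05 equiv), Et2O, 0 °C; solvent switch to toluene; 10 (1.0 equiv), rt; toluene solution washed (aq. NaHCO3) and dried (Na2SO4) without isolation; then epi-9-amino-9-deoxyquinidine-derived 3,5-bis(trifluoromethyl)phenyl thiourea (10 mol %), toluene, −20 °C
Reagents that add atoms: none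
Why: Proposed new method: the bromomagnesium phenoxide 11 should bind the acyl chloride at magnesium and be acylated at its ortho carbon (the future C4a) through a six-membered coordinated transition state, giving after the wash the magnesium-free 2′-hydroxychalcone 12, which the bifunctional amine–thiourea then closes to ring C by a 6-endo-trig oxa-Michael addition of O1 to C2; the closest known reaction types are the ortho-C-acylation of bromomagnesium phenoxides with acyl chlorides and the cinchona-thiourea-catalysed intramolecular oxa-Michael addition of phenols to enones (2-substituted chromans, and flavanones carrying a 3-alkoxycarbonyl activating group), whereas their one-pot union and the closure of a chalcone without such an activating group are not established. C2 is the only new stereocentre and is under catalyst control: the thiourea hydrogen-bonds the C4 carbonyl, the quinuclidine nitrogen takes up and relays the O1 proton, and O1 should be delivered to the Si face of C2 to give the 2S configuration. Carbon rather than oxygen acylation is secured by the magnesium template in toluene and by the phloroglucinol pattern of ring A (C4a ortho to O1 and ortho/para to the two MOM-protected oxygens); the two ortho carbons of 11 are equivalent and the para carbon is blocked by the geranyl chain. The regiochemistry of ring closure (6-geranyl, not 8-geranyl) is secured because O1 is the only free hydroxyl of ring A. Enantioselectivity needs the closure to stay under kinetic control, which the electron-poor 4-acetoxy-3,5-dimethoxyphenyl group (more electrophilic C2, flavanone expected to be strongly favoured at equilibrium) and the low temperature should ensure. The magnesium chelate of 12 is not expected to cyclise, so no racemic background closure should occur before the catalyst is added.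

Step 8
Reactants: 13 4-[(2S)-6-[(2E)-3,7-dimethylocta-2,6-dien-1-yl]-5,7-bis(methoxymethoxy)-4-oxo-3,4-dihydro-2H-chromen-2-yl]-2,6-dimethoxyphenyl acetate
Product: 14 (2S)-6-[(2E)-3,7-dimethylocta-2,6-dien-1-yl]-5,7-dihydroxy-2-(4-hydroxy-3,5-dimethoxyphenyl)-2,3-dihydro-4H-chromen-4-one (target)
Conditions: HCl (3 M aq., 5 equiv), MeOH, 40 °C
Reagents that add atoms: none
Why: Acid-catalysed methanolysis should cleave both MOM acetals (acetal exchange) and the aryl acetate (transesterification) in one pot, the mild temperature being chosen to spare the geranyl chain and the configuration at C2.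

**Compound list**

1 | phloroglucinol (benzene-1,3,5-triol) | Oc1cc(O)cc(O)c1 | starting material
2 | 3,5-bis(methoxymethoxy)phenol | COCOc1cc(O)cc(OCOC)c1 | intermediate
3 | [3,5-bis(methoxymethoxy)phenoxy]tri(propan-2-yl)silane | COCOc1cc(OCOC)cc(O[Si](C(C)C)(C(C)C)C(C)C)c1 | intermediate
4 | geranyl bromide, (2E)-1-bromo-3,7-dimethylocta-2,6-diene | BrC/C=C(\C)CCC=C(C)C | starting material
5 | {2,6-bis(methoxymethoxy)-4-[tri(propan-2-yl)silyloxy]phenyl}lithium | [Li]c1c(OCOC)cc(O[Si](C(C)C)(C(C)C)C(C)C)cc1OCOC | intermediate
6 | {4-[(2E)-3,7-dimethylocta-2,6-dien-1-yl]-3,5-bis(methoxymethoxy)phenoxy}tri(propan-2-yl)silane | COCOc1cc(O[Si](C(C)C)(C(C)C)C(C)C)cc(OCOC)c1C/C=C(\C)CCC=C(C)C | intermediate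
7 | 4-[(2E)-3,7-dimethylocta-2,6-dien-1-yl]-3,5-bis(methoxymethoxy)phenol | COCOc1cc(O)cc(OCOC)c1C/C=C(\C)CCC=C(C)C | intermediate
8 | sinapic acid, (2E)-3-(4-hydroxy-3,5-dimethoxyphenyl)prop-2-enoic acid | COc1cc(/C=C/C(=O)O)cc(OC)c1O | starting material
9 | (2E)-3-[4-(acetyloxy)-3,5-dimethoxyphenyl]prop-2-enoic acid | COc1cc(/C=C/C(=O)O)cc(OC)c1OC(C)=O | intermediate
10 | 4-[(1E)-3-chloro-3-oxoprop-1-en-1-yl]-2,6-dimethoxyphenyl acetate (O-acetylsinapoyl chloride) | COc1cc(/C=C/C(=O)Cl)cc(OC)c1OC(C)=O | intermediate
11 | bromomagnesium 4-[(2E)-3,7-dimethylocta-2,6-dien-1-yl]-3,5-bis(methoxymethoxy)phenoxide | COCOc1cc(O[Mg]Br)cc(OCOC)c1C/C=C(\C)CCC=C(C)C | intermediate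
12 | 4-[(1E)-3-{3-[(2E)-3,7-dimethylocta-2,6-dien-1-yl]-6-hydroxy-2,4-bis(methoxymethoxy)phenyl}-3-oxoprop-1-en-1-yl]-2,6-dimethoxyphenyl acetate (2′-hydroxychalcone) | COc1cc(/C=C/C(=O)c2c(O)cc(OCOC)c(C/C=C(\C)CCC=C(C)C)c2OCOC)cc(OC)c1OC(C)=O | intermediate
13 | 4-[(2S)-6-[(2E)-3,7-dimethylocta-2,6-dien-1-yl]-5,7-bis(methoxymethoxy)-4-oxo-3,4-dihydro-2H-chromen-2-yl]-2,6-dimethoxyphenyl acetate | COc1cc([C@@H]2CC(=O)c3c(cc(OCOC)c(C/C=C(\C)CCC=C(C)C)c3OCOC)O2)cc(OC)c1OC(C)=O | intermediate
14 | (2S)-6-[(2E)-3,7-dimethylocta-2,6-dien-1-yl]-5,7-dihydroxy-2-(4-hydroxy-3,5-dimethoxyphenyl)-2,3-dihydro-4H-chromen-4-one | COc1cc([C@@H]2CC(=O)c3c(cc(O)c(C/C=C(\C)CCC=C(C)C)c3O)O2)cc(OC)c1O | target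

**Step count and risks**

Total step count: 8. Longest linear sequence: 6 steps (steps 1, 2, 3, 4, 7, 8).

Steps most likely to fail:

1. Step 7 (proposed new method). What may go wrong: insufficient facial selectivity in the oxa-Michael closure, or erosion of enantiomeric purity through reversible ring opening, so that 13 is formed with low optical purity. Fallback (known chemistry, sets out from 7 and 10, returns at 13): the magnesium-phenoxide acylation is run on its own and chalcone 12 is isolated. A base-mediated chalcone–flavanone isomerisation (Et3N, toluene, 70 °C) should then give racemic 4-[6-geranyl-5,7-bis(methoxymethoxy)-4-oxochroman-2-yl]-2,6-dimethoxyphenyl acetate F1. Preparative chromatography of F1 on a chiral stationary phase should deliver 13, and the unwanted enantiomer can be re-equilibrated through 12 with base and recycled.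

2. Step 3. What may go wrong: attack of the aryl nucleophile at the tertiary allyl terminus (SN2′), scrambling of the 2E geometry, or incomplete lithiation. Fallback (sets out from 3, returns at 6): the aryllithium 5 is quenched with iodine to give {4-iodo-3,5-bis(methoxymethoxy)phenoxy}tri(propan-2-yl)silane F2. A ligand-controlled, α-selective Suzuki–Miyaura allyl–aryl coupling of F2 with geranylboronic acid pinacol ester (Pd(OAc)2, a bulky biarylphosphine such as t-BuXPhos, K3PO4, THF/H2O) should then give 6 with the linear 2E chain.

3. Step 8. What may go wrong: acid-promoted cyclisation of the geranyl chain onto the flanking C5 and C7 hydroxyls, addition of methanol or HCl to the chain, or acid-mediated opening of ring C at the p-hydroxybenzylic C2–O1 bond with loss of configuration. Fallback (sets out from 13, returns at 14): the deprotection is split into two non-protic stages. Lewis acid/thiol acetal cleavage (ZnBr2, n-PrSH, CH2Cl2, 0 °C) should remove both MOM ethers and give 4-[(2S)-6-geranyl-5,7-dihydroxy-4-oxochroman-2-yl]-2,6-dimethoxyphenyl acetate F3. Neutral deacetylation of F3 (NH4OAc, aqueous MeOH, rt) should then give 14.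

**Further compounds**

F1 | step 7 | racemic 4-[6-[(2E)-3,7-dimethylocta-2,6-dien-1-yl]-5,7-bis(methoxymethoxy)-4-oxo-3,4-dihydro-2H-chromen-2-yl]-2,6-dimethoxyphenyl acetate | COc1cc(C2CC(=O)c3c(cc(OCOC)c(C/C=C(\C)CCC=C(C)C)c3OCOC)O2)cc(OC)c1OC(C)=O
F2 | step 3 | {4-iodo-3,5-bis(methoxymethoxy)phenoxy}tri(propan-2-yl)silane | COCOc1cc(O[Si](C(C)C)(C(C)C)C(C)C)cc(OCOC)c1I
F3 | step 8 | 4-[(2S)-6-[(2E)-3,7-dimethylocta-2,6-dien-1-yl]-5,7-dihydroxy-4-oxo-3,4-dihydro-2H-chromen-2-yl]-2,6-dimethoxyphenyl acetate | COc1cc([C@@H]2CC(=O)c3c(cc(O)c(C/C=C(\C)CCC=C(C)C)c3O)O2)cc(OC)c1OC(C)=O
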